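Which flask ends with the longer chains turns on a count the earlier runs do not show, the chains begun, so I follow one molecule of initiator and ask what can become of it.

all flasks: initiator 10 mM

| flask | free monomer | transfer agent | remark | time |
|---|---|---|---|---|
| amber | 0.18 M | 6 mM | run made earlier |  |
| grey | 0.26 M | 6 mM | run made earlier |  |
| teal | 0.23 M | 6 mM | run made earlier |  |
| Thursday's | 0.20 M | 6.00 mM |  | 3.0 h |
| Sunday's | 0.30 M | 6.00 mM |  | 3.0 h |

- amber (time / h: monomer in chains / %, free monomer / %): 0.667: 10.5, 89.0; 1.33: 21.2, 78.5; 2.00: 31.4, 69.0; 2.50: 36.9, 63.7; 3.00: 42.1, 57.7
- grey (time / h: monomer in chains / %, free monomer / %): 0.250: 3.5, 96.8; 0.833: 14.5, 85.1; 1.33: 23.6, 77.6; 2.00: 31.8, 67.4; 3.00: 42.8, 57.4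
- teal (time / h: monomer in chains / %, free monomer / %): 0.250: 4.6, 95.4; 0.833: 13.9, 85.4; 1.33: 22.7, 78.0; 2.00: 32.2, 68.8; 3.00: 42.1, 57.2

(each reading ± 0.5 percentage points)

- which of the two ends with the longer chains by the average number of monomer units in a chain (chains begun, living or dead) ("neither" if they lie within 10%) (Thursday's / Sunday's / neither)
- average number of monomer units in a chain (chains begun, living or dead) at the end, Thursday's
- average number of monomer units in a chain (chains begun, living or dead) at the end, Sunday's

- the average divides the monomer in chains by the number of chains begun, living and dead together
- candidate steps: free monomer + living end -> monomer in chains + living end; living end + transfer agent -> dead chain; free monomer + initiator -> living end + monomer in chains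
- the earlier runs do not show the number of chains; that part of a forecast is a guess

The runs end alike: at 3.0 h the monomer in chains stands at 42.1%, 42.8% and 42.1% of very different charges, and I carry the mean over to both new flasks, though Sunday's lies beyond the charges tried.

X = 42.3%

In the first extreme every molecule of initiator begins a chain at once, and since a dead chain still counts as begun, the transfer agent changes nothing in the count:

Thursday's: X [free monomer] / [initiator] = 8.47
Sunday's: X [free monomer] / [initiator] = 12.7

This figure, the units per charged initiator, is a floor at that conversion: one molecule begins one chain, so fewer chains than the charge mean longer chains.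

In the second extreme initiator trickles in throughout, so chains keep beginning to the end and the length lies above the floor. The teal readings give the rate per free monomer:

early: 0.189 h⁻¹
late: 0.185 h⁻¹

The two readings match, but the early window covers the start, where the grey readings go from 0.130 h⁻¹ to 0.221 h⁻¹ over their first two intervals, and a level rate, the pseudo-first-order course, shows no more than living ends roughly level, ends begun against ends lost to the transfer agent, and not when the chains began. So the readings do not place the flasks between the extremes, and I commit to the floor as the low end of a guess, with Sunday's longer by a factor 1.50 if both flasks begin equally many chains, well beyond the margin. The count remains a guess.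

The forecast says Sunday's, with 8.5 and 12.6, and notes that “initiation may be incomplete”; its Sunday's figure stands just below mine, as it takes the conversion as 42%.

The flasks give Sunday's: 8.48 units on Thursday's, 12.9 on Sunday's.

    free monomer + living end → monomer in chains + living end, rate k1*[living end]*[free monomer] (k = 27.6 L mol⁻¹ h⁻¹)
    living end + transfer agent → dead chain (kL = 65.4 L mol⁻¹ h⁻¹)
    free monomer + initiator → living end + monomer in chains (k = 10.2 L mol⁻¹ h⁻¹)

In Thursday's flask the half-life of initiator at 3.00 h is 0.59 h, shorter than the 4.3 h of free monomer by chain growth, and half of the chain starting is done by 0.343 h, half of the growth by 1.41 h. Of its initiator 0.90% stands unreacted at the end, and the floor 8.47 lies beside the 8.48 found. The flask like Thursday's but with 0.025 M of initiator holds 77.4% monomer in chains, so 8.47 scaled by that conversion over X and by the initiator charges becomes 6.19 units per charged initiator, and with 3.7% of that initiator left its length is 6.43.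

Readings and results stem from a simulated flask with constants of no real substance; scatter was added.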